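The earlier runs and the new flask are simulated for substances that don't exist; scatter was added.

- A small charge, 0.050 M of substrate with 0.0525 M of reagent, goes into one bath for 30 h, and the bath is chosen here by how long target is reckoned to last beside the spare reagent.

| flask | substrate | reagent | temperature | remark | time |
|---|---|---|---|---|---|
| theta | 0.070 M | 0.0525 M | 20 °C | run made earlier |  |
| delta | 0.11 M | 0.0525 M | 62 °C | run made earlier |  |
| gamma | 0.050 M | 0.079 M | 20 °C | run made earlier |  |
| cedar | 0.050 M | 0.0525 M | 100 °C |  | 30 h |
| birch | 0.050 M | 0.0525 M | 25 °C |  | 30 h |
| larch | 0.050 M | 0.0525 M | 50 °C |  | 30 h |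
| elm | 0.050 M | 0.0525 M | 75 °C |  | 30 h |

- theta (time / h: target / %, over-reaction product / %, substrate / %): 120: 7, 9, 3; 240: 4, 17, 2; 480: 4, 19, 1; 720: 0, 20, 0; 1440: 0, 23, 0
- delta (time / h: target / %, over-reaction product / %, substrate / %): 15.0: 5, 14, 0; 30.0: 0, 14, 0; 48.0: 0, 17, 0; 96.0: 0, 17, 0; 192: 0, 16, 0
- gamma (time / h: target / %, over-reaction product / %, substrate / %): 120: 11, 25, 1; 480: 1, 36, 0; 720: 1, 37, 0; 960: 0, 34, 3; 1440: 1, 35, 1

(scatter of a reading: 1.5 percentage points)

- percentages count the substrate that a species holds: one homo dimer counts as two
- what may be going on: reagent + target -> over-reaction product; substrate + reagent <-> target + released group; 2 substrate -> homo dimer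

- the flask with the highest share of target in all that became target or over-reaction product ("all alike" if they lie within 1.5 percentage points) (cedar / birch / larch / elm / all alike)
- share of target in all that became target or over-reaction product, cedar
- share of target in all that became target or over-reaction product, birch
- share of target in all that became target or over-reaction product, larch
- share of target in all that became target or over-reaction product, elm

- With reagent taken as roughly steady, over-reaction is pseudo-first-order in target, so for target made at the start the share of target in target plus over-reaction product falls as exp(−time/life).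
- My reckoning starts from the first readings, which give a life of 101 h in gamma and 145 h in theta.
- Each over-reaction product has taken two reagents. Dividing by the mean reagent up to that reading gives constants of 0.155 M⁻¹ h⁻¹ in gamma and 0.157 M⁻¹ h⁻¹ in theta, both read from scattered readings.
- The same reckoning on delta at 15.0 h gives 2.59 M⁻¹ h⁻¹ at 62 °C, which is 16.5 times the constant of theta at 20 °C.
- Spreading that factor evenly in the logarithm from theta to delta gives 0.220 M⁻¹ h⁻¹ at 25 °C.
- The plateaus of theta and gamma suggest that about 29.5% of the substrate reaches target, which leaves 0.0377 M of reagent. So birch has a target life of 121 h, the time for the share to fall to exp(−1) of its start.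
- Over 30 h that life leaves 78.0% in birch. The same spreading divides that life by 5.30 for larch and gives 26.8% there, so the charge goes into the birch bath.
- The forecast also names birch, from “followed by slower target-to-over-product conversion”, with 0% for cedar, 74% for birch, 22% for larch and 0.5% for elm. My birch and larch figures stand above these.
- The highest share is in birch: 71.8% in birch, 6.73% in larch, 0% in elm and 0% in cedar, so larch lies 15 percentage points below the forecast. At 30.0 h in birch, target is made at 0.578 times the rate at which it is used, each step taken net. The target life of 121 h gave 78.0%, whereas the share found in birch corresponds to a life of 90.5 h, which is shorter.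

    reagent + target → over-reaction product (k = 0.368 M⁻¹ h⁻¹, Ea = 72.0 kJ mol⁻¹)
    substrate + reagent ⇌ target + released group (K = 3.00, k = 0.908 M⁻¹ h⁻¹, Ea = 79.0 kJ mol⁻¹, ΔH = −8.00 kJ mol⁻¹)
    2 substrate → homo dimer (k = 2.81 M⁻¹ h⁻¹, Ea = 73.0 kJ mol⁻¹)
    (constants at 25 °C)

- Birch left until 3.0 d: the life of 90.5 h gives a share of 45.1%, and the computed flask gives 44.9%.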